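Partner, the dissolved gas, is the molecule I follow. By the proposed steps it meets a fork: free catalyst takes it and a product follows, or it goes to decomposed reagent.

| flask | substrate | gas | free catalyst | remark | time |
|---|---|---|---|---|---|
| maple | 0.042 M | 40 mM (held) | 0.19 mM | run made earlier |  |
| elm | 0.063 M | 40 mM (held) | 0.19 mM | run made earlier |  |
| flask | 0.084 M | 40 mM (held) | 0.19 mM |  | 5.0 h |

- maple (time / h: product / %, substrate / %): 0.500: 3.7, 95.8; 1.50: 21.0, 78.6; 3.00: 54.4, 46.6; 4.00: 73.6, 25.9; 6.00: 98.6, 0.1
- elm (time / h: product / %, substrate / %): 0.500: 3.3, 96.6; 1.50: 14.0, 85.0; 3.00: 37.1, 62.4; 4.00: 49.7, 48.6; 6.00: 77.5, 21.4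

(readings scatter by 1 percentage point)

* product at 5.0 h, in percent of the substrate charged
* concentration of partner in solution at 5.0 h, in percent of saturation

- at the start none of partner is dissolved
- steps that have been proposed: partner + free catalyst -> catalyst intermediate A; substrate + catalyst intermediate A <-> catalyst intermediate B; catalyst intermediate B <-> by-product + catalyst intermediate C; catalyst intermediate C -> free catalyst + product; gas <-> partner; partner -> decomposed reagent

Which numbers must be good? The slope comes first. Between 1.50 h and 4.00 h the maple run gains 8.84 mM h⁻¹. Between 1.50 h and 4.00 h the elm run gains 9.00 mM h⁻¹. These slopes are alike, so between those times product in these two runs reads as zero order in substrate. I carry their mean, R, the steady product rate per litre: 8.92 mM h⁻¹. Over 5.0 h, their gap moves y, the product in percent of the substrate charged, by 0.95 percentage points.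

The lag L is the time lost before that slope. Elm gives 0.488 h and maple gives 0.533 h, and that gap moves y by 0.48 points, less than the gap in slope does. The substrate charge c is the divisor.

So for this flask at time t, y = R(t − L)/c gives 47.9%. For sat, the product readings give me no figure.

The forecast says 47%, slightly below mine, and 65%, with the remark: “Saturation is poorly determined, because the runs cannot separate transfer from consumption”.

The flask gives 49.2% and 26.2%.

    partner + free catalyst → catalyst intermediate A (k = 88.0 M⁻¹ min⁻¹)
    substrate + catalyst intermediate A ⇌ catalyst intermediate B (K = 24.0 M⁻¹, k = 960 M⁻¹ min⁻¹)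
    catalyst intermediate B ⇌ by-product + catalyst intermediate C (K = 0.0200 M, k = 170 min⁻¹)
    catalyst intermediate C → free catalyst + product (k = 37.0 min⁻¹)
    gas ⇌ partner, rate k5*(csat - [partner]) (kL = 0.00710 min⁻¹)
    partner → decomposed reagent (k = 0.00530 min⁻¹)

Taken alone, with concentrations as charged, the step to catalyst intermediate A gives partner a half-life of 0.69 h, shorter than the 2.2 h of decomposition alone. Carried to this flask read at 8.0 h, R and L give 79.7%, and that reading holds 80.1% product.

The numbers in the tables are calculated with made-up constants; the scatter is artificial.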